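## Analysis of the target

The target is a 2-aryl-3-methyl-2,3-dihydro-1,4-benzodioxine, numbered here O1, C2, C3, O4, C4a, C5 to C8, C8a. Ring A is a 1,2,3-trioxygenated benzene with OMe on C5 and allyl on C7, ring B is the 1,4-dioxane, and ring C, on C2, is a 4-hydroxy-3,5-dimethoxyphenyl group. The two ring oxygens are not equivalent: O4, on C4a next to C5–OMe, carries the methyl-bearing C3, and O1, on C8a, carries the benzylic C2, so reversed regiochemistry gives a constitutional isomer. C2 and C3 are both R, and the aryl and methyl groups are trans (both equatorial on the half-chair). C2 is a benzylic ether para to a free phenol, so the C2–O1 bond ionises with acid and C2 can settle into the more stable trans arrangement. C3 is therefore the centre that must be set absolutely, and it carries only O, CH3 and H as handles. The terminal allyl group rules out hydrogenolysis and conditions that make metal hydrides, and the electron-rich phenol and catechol stages are air-sensitive. The feature that invites the key move: O1 and O4 stand on the neighbouring carbons C8a and C4a, so at the quinone oxidation level ring A holds an O=C8a–C4a=O heterodiene that can take up C2–C3 in one cycloaddition, and C2, bound to O1, becomes a lactol carbon once the C2–aryl bond is cut.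

## Retrosynthetic reasoning

**C2–aryl bond (15 to 12 + 13).** The first cut is the C–C bond between C2 and ring C, not a C–O bond. C2 is attached to O1, so removing the aryl group as a nucleophile leaves oxocarbenium ion 14, the ionised form of lactol 12. The nucleophile is 2,6-dimethoxyphenol 13 itself, which reacts at the carbon para to its hydroxyl group. This takes ring C out of the problem as an unprotected commercial phenol and leaves a precursor whose only fixed stereocentre is C3. Forward, the aryl group has to enter trans to the C3 methyl group; approach anti to the methyl group and reversible ionisation of the C2–O1 bond both favour this.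

**O4–C3 and O1–C2 bonds (12 to 9 + 8, the key disconnection).** Lactol 12 is the formal [4+2] adduct of o-quinone 9 (the O=C–C=O heterodiene of ring A) and the enol form of propanal 8. Both C–O bonds of ring B are cut at once. Forward, 8 reacts as its chiral enamine 10 with a chiral secondary amine as catalyst, and aminal 11 is hydrolysed. The gain is ring B, the C3 stereocentre and the placing of the two oxygens in one catalytic operation, from an achiral quinone and a three-carbon aldehyde, without protecting groups. The forward reaction has to achieve C–O rather than C–C bond formation, bonding of C3 to the oxygen next to the OMe-bearing carbon, and facial control at C3.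

**9 to 7.** o-Quinone 9 is not stored. It is the dehydrogenation product of catechol 7 and is made and used in solution.

**7 to 5.** Catechol 7 comes from salicylaldehyde 5 by Dakin oxidation. The formyl carbon is exchanged for the O1 hydroxyl group by way of formate 6, which puts the second oxygen exactly beside the existing phenol.

**5 to 2 to 1.** The allyl group para to the phenol in 5 is delivered by a para-Claisen rearrangement of allyl ether 2. Both ortho positions are blocked, so the allyl group passes through dienones 3 and 4 to the para carbon. Ether 2 is the O-allyl ether of commercial o-vanillin 1.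

## Alternatives that were turned down

**Alternative 1:** the textbook route through an open-chain 8-O-4' carbinol.
- Disconnection: O1–C2 last, O4–C3 before it.
- Forward key step: the oxygen next to C–OMe of a mono-protected form of 7 is alkylated with inversion by a lactate ester (Mitsunobu). The ester is taken to the aldehyde, a protected ring-C aryl Grignard reagent is added, and after deprotection carbinol A1 is cyclised by acid through the p-hydroxybenzylic cation to 15.
- Turned down because each operation makes one bond and the chirality is stoichiometric. The two oxygens of 7 must be told apart by protection. The ring-C phenol needs a protecting group that cannot be benzyl, since hydrogenolysis would reduce the allyl group. The α-aryloxy aldehyde can enolise during the Grignard addition. The count is eight to nine steps for a ring closure that is in the end under the same thermodynamic control used here.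

**Alternative 2:** biomimetic oxidative coupling.
- Disconnection: O4–C3 and O1–C2, both to a C6–C3 unit.
- Forward key step: catechol 7 and propenylphenol A2 are oxidised together (Ag2O). The phenoxy radicals couple at C3–O4 and O1 traps the p-quinone methide, giving the benzodioxane as racemate A3.
- Turned down because the C3 centre forms in a radical–radical coupling with no chiral agent bound, so a resolution that discards half of the material would follow. C–C couplings of A2 with itself and with 7 compete. A catalysed cycloaddition of 9 with A2 would have to control a styrene that offers no covalent handle near C3, unlike the aldehyde used in the chosen route.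

**Alternative 3:** double O-arylation of a preformed diol.
- Disconnection: both aryl–O bonds, C4a–O4 and C8a–O1.
- Forward key step: silyl ether A4 of A2 is dihydroxylated (Sharpless asymmetric dihydroxylation, AD-mix-β) to threo diol A5. Copper- or palladium-catalysed double etherification with dibromide A6 closes ring B with retention to A7, and desilylation gives 15.
- Turned down because nothing decides which hydroxyl group meets which C–Br bond, so the regioisomeric benzodioxane is expected as well. Secondary alkoxides on an electron-rich, ortho-substituted aryl bromide invite β-hydride elimination, which oxidises the benzylic carbinol, and the metal hydrides so formed can move the allyl double bond. A6 needs several steps of its own, and the route needs a protecting group and six to seven steps.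

Key step: step 4

Remark on the chemistry: lactol 12 is carried as a mixture of its two C2 epimers, which is of no consequence because C2 is ionised in step 5.

## Route

**Step 1**
Reactants: 1 2-hydroxy-3-methoxybenzaldehyde (o-vanillin)
Product: 2 3-methoxy-2-(prop-2-en-1-yloxy)benzaldehyde
Conditions: allyl bromide (1.2 equiv), K2CO3 (1.5 equiv), DMF, rt
Reagents that add atoms: allyl bromide, C=CCBr
Why: Williamson O-alkylation of the acidic salicylaldehyde phenol (SN2 on allyl bromide); the aldehyde is inert to carbonate and no stereocentre is formed.

**Step 2**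
Reactants: 2 3-methoxy-2-(prop-2-en-1-yloxy)benzaldehyde
Product: 5 2-hydroxy-3-methoxy-5-(prop-2-en-1-yl)benzaldehyde, via ortho-dienone 3 (not isolated), via para-dienone 4 (not isolated)
Conditions: N,N-diethylaniline, 195 °C, argon
Reagents that add atoms: none
Why: Para-Claisen rearrangement: with both ortho positions blocked, a [3,3] shift to an ortho carbon (shown for the OMe-bearing one) gives dienone 3, a Cope [3,3] shift carries the allyl group on to the para carbon (dienone 4), and enolisation gives phenol 5.

**Step 3**
Reactants: 5 2-hydroxy-3-methoxy-5-(prop-2-en-1-yl)benzaldehyde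
Product: 7 3-methoxy-5-(prop-2-en-1-yl)benzene-1,2-diol, via aryl formate 6 (not isolated)
Conditions: 30% aq H2O2 (1.3 equiv), NaOH (2 equiv), THF–H2O, 0 °C to rt, N2; then aq HCl
Reagents that add atoms: hydrogen peroxide, OO
Why: Dakin oxidation: the hydroperoxide anion adds to the aldehyde, the electron-rich ortho-hydroxyaryl group migrates to oxygen to give formate 6, and 6 is saponified in the flask; alkaline H2O2 does not epoxidise the isolated terminal alkene.

**Step 4**
Reactants: 7 3-methoxy-5-(prop-2-en-1-yl)benzene-1,2-diol; 8 propanal
Product: 12 (3R)-5-methoxy-3-methyl-7-(prop-2-en-1-yl)-2,3-dihydro-1,4-benzodioxin-2-ol (both C2 epimers), via o-quinone 9 (not isolated), via enamine 10 (not isolated), via aminal 11 (not isolated)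
Conditions: Ag2O (2 equiv), Na2SO4, CH2Cl2, −20 °C, cold filtration; filtrate added slowly to 8 (3 equiv) and (R)-2-[diphenyl(trimethylsilyloxy)methyl]pyrrolidine (20 mol %), CH2Cl2, −40 °C; then pH 7 phosphate buffer, THF, 0 °C
Reagents that add atoms: water, O (hydrolysis of aminal 11 puts the hydroxyl oxygen on C2; the same amount of water is released when enamine 10 forms)
Why: Ag2O dehydrogenates catechol 7 to o-quinone 9, whose O=C1–C2=O unit is an electron-poor heterodiene, while propanal 8 and the secondary amine condense to the electron-rich E-enamine 10. The two combine in an inverse-electron-demand hetero-Diels–Alder reaction (formal [4+2]) that is expected to be asynchronous: the enamine β-carbon bonds to a quinone oxygen (O4–C3) and the phenoxide so formed adds to the iminium carbon (O1–C2), a 6-exo-trig closure of ring B to aminal 11, which the water set free on enamine formation hydrolyses to lactol 12 with return of the catalyst. The closest known reaction type is the secondary-amine-catalysed enantioselective α-aryloxylation of aldehydes with tetrahalo-o-quinones, together with the classical [4+2] addition of enamines to o-quinones that gives 1,4-benzodioxanes. C3 is set by the catalyst: the diphenyl(trimethylsilyloxy)methyl group of the R pyrrolidine shields one face of the s-trans E-enamine, the quinone oxygen arrives at the open Re face of the β-carbon, and this gives 3R (the S catalyst would give 3S). The C2 centre of 11 and 12 is not controlled and need not be, because it is planar in cation 14 in step 5. The step needs regioselectivity, since C3 must bond to the oxygen on the carbon next to C–OMe: in 9 the 3-methoxy and 5-allyl groups both donate into C1=O (MeO–C3=C4–C5=C6–C1=O is a vinylogous ester), so C2=O is the electron-poor carbonyl, and attack on its oxygen leaves the charge on O1, the phenoxide with one ortho oxygen and no para alkyl group. It also needs O- rather than C-attack and must outrun tautomerisation of 9 through its allylic CH2 group: C3 and C5 of 9 are substituted, C4 is the hindered β-carbon of an enol ether, and the quinone is kept cold, free of added base and at low concentration by slow addition to an excess of 10.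

**Step 5**
Reactants: 12 (3R)-5-methoxy-3-methyl-7-(prop-2-en-1-yl)-2,3-dihydro-1,4-benzodioxin-2-ol; 13 2,6-dimethoxyphenol
Product: 15 4-[(2R,3R)-5-methoxy-3-methyl-7-(prop-2-en-1-yl)-2,3-dihydro-1,4-benzodioxin-2-yl]-2,6-dimethoxyphenol, via oxocarbenium ion 14 (not isolated)
Conditions: 13 (1.1 equiv), Sc(OTf)3 (10 mol %), 4 Å molecular sieves, CH2Cl2, −20 °C to rt
Reagents that add atoms: none
Why: Friedel–Crafts arylation of a lactol through its oxocarbenium ion (the reaction type of aryl C-glycosylation): Sc(OTf)3 ionises the C2–OH bond to cation 14, which phenol 13 attacks with its carbon para to the hydroxyl group, the position activated by OH and free of ortho hindrance. The aryl group should enter anti to the C3 methyl group, and because the new C2–O1 bond is a benzylic ether para to a free phenol it ionises reversibly under the acid, so C2 settles in the trans (2R) arrangement with both substituents equatorial; C3 is not touched.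

## Compound list

1 | 2-hydroxy-3-methoxybenzaldehyde (o-vanillin) | COc1cccc(C=O)c1O | starting material
2 | 3-methoxy-2-(prop-2-en-1-yloxy)benzaldehyde | C=CCOc1c(OC)cccc1C=O | intermediate
3 | 5-methoxy-6-oxo-5-(prop-2-en-1-yl)cyclohexa-1,3-diene-1-carbaldehyde (ortho-dienone) | C=CCC1(OC)C=CC=C(C=O)C1=O | intermediate (not isolated)
4 | 5-methoxy-6-oxo-3-(prop-2-en-1-yl)cyclohexa-1,4-diene-1-carbaldehyde (para-dienone) | C=CCC1C=C(C=O)C(=O)C(OC)=C1 | intermediate (not isolated)
5 | 2-hydroxy-3-methoxy-5-(prop-2-en-1-yl)benzaldehyde | C=CCc1cc(C=O)c(O)c(OC)c1 | intermediate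
6 | 2-hydroxy-3-methoxy-5-(prop-2-en-1-yl)phenyl formate | C=CCc1cc(OC=O)c(O)c(OC)c1 | intermediate (not isolated)
7 | 3-methoxy-5-(prop-2-en-1-yl)benzene-1,2-diol | C=CCc1cc(O)c(O)c(OC)c1 | intermediate
8 | propanal | CCC=O | starting material
9 | 3-methoxy-5-(prop-2-en-1-yl)cyclohexa-3,5-diene-1,2-dione (o-quinone) | C=CCC1=CC(=O)C(=O)C(OC)=C1 | intermediate (not isolated)
10 | (2R)-2-[diphenyl(trimethylsilyloxy)methyl]-1-[(1E)-prop-1-en-1-yl]pyrrolidine (enamine) | C/C=C/N1CCC[C@@H]1C(c1ccccc1)(c1ccccc1)O[Si](C)(C)C | intermediate (not isolated)
11 | (2R)-2-[diphenyl(trimethylsilyloxy)methyl]-1-[(2S,3R)-5-methoxy-3-methyl-7-(prop-2-en-1-yl)-2,3-dihydro-1,4-benzodioxin-2-yl]pyrrolidine (aminal, drawn as the trans adduct of the E-enamine) | C=CCc1cc(OC)c2c(c1)O[C@H](N1CCC[C@@H]1C(c1ccccc1)(c1ccccc1)O[Si](C)(C)C)[C@@H](C)O2 | intermediate (not isolated)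
12 | (3R)-5-methoxy-3-methyl-7-(prop-2-en-1-yl)-2,3-dihydro-1,4-benzodioxin-2-ol (both C2 epimers) | C=CCc1cc(OC)c2c(c1)OC(O)[C@@H](C)O2 | intermediate
13 | 2,6-dimethoxyphenol | COc1cccc(OC)c1O | starting material
14 | (3R)-5-methoxy-3-methyl-7-(prop-2-en-1-yl)-3H-1,4-benzodioxin-1-ium (oxocarbenium ion) | C=CCc1cc(OC)c2c(c1)[O+]=C[C@@H](C)O2 | intermediate (not isolated)
15 | 4-[(2R,3R)-5-methoxy-3-methyl-7-(prop-2-en-1-yl)-2,3-dihydro-1,4-benzodioxin-2-yl]-2,6-dimethoxyphenol | C=CCc1cc(OC)c2c(c1)O[C@H](c1cc(OC)c(O)c(OC)c1)[C@@H](C)O2 | target

## Step count and least certain steps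

Total step count: 5. Longest linear sequence: 5 steps (1 to 2 to 5 to 7 to 12 to 15); 8 and 13 enter as commercial compounds.

**Step 4 (key step).**
- Most likely to go wrong:
  - loss of the quinone before it meets the enamine, by tautomerisation through the allylic CH2 group or by conjugate addition of the secondary amine at C6, which would also consume the catalyst;
  - C–C instead of C–O bond formation at C6;
  - erosion of enantiomeric purity if the lactol opens to the α-aryloxy aldehyde and enolises during hydrolysis.
- Fallback: it leaves the cycloaddition and takes C3 from the chiral pool. It sets out from 5 and comes back at 12. Mitsunobu etherification of the phenol of 5 with ethyl (S)-lactate (PPh3, DIAD, THF, inversion) should give ethyl (2R)-2-[2-formyl-6-methoxy-4-(prop-2-en-1-yl)phenoxy]propanoate F1. Baeyer–Villiger oxidation of the aryl aldehyde (mCPBA, NaHCO3, CH2Cl2, 0 °C, where the electron-rich aryl group migrates faster than the terminal alkene is epoxidised) gives ethyl (2R)-2-[2-(formyloxy)-6-methoxy-4-(prop-2-en-1-yl)phenoxy]propanoate F2. Methanolysis of the formate (NaHCO3, MeOH) frees ethyl (2R)-2-[2-hydroxy-6-methoxy-4-(prop-2-en-1-yl)phenoxy]propanoate F3, which closes under catalytic TsOH in warm toluene to (3R)-5-methoxy-3-methyl-7-(prop-2-en-1-yl)-1,4-benzodioxin-2(3H)-one F4. DIBAL-H at −78 °C reduces the lactone to lactol 12. The former formyl carbon becomes C8a–O1, so the regiochemistry is fixed by construction.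

**Step 5.**
- Most likely to go wrong:
  - over-reaction by a second Friedel–Crafts event, since the benzylic C2–O1 bond of the product ionises under the same acid and a second molecule of 13 can capture the cation irreversibly with ring opening;
  - partial loss of configuration at C3 by reversible deprotonation of cation 14 to the enol ether;
  - self-condensation through the activated C6 and C8 positions of ring A.
- Fallback: it replaces the phenol nucleophile by an aryl-metal reagent and separates C–C bond formation from ring closure. It sets out from 12 and comes back at 15. Commercial 4-bromo-2,6-dimethoxyphenol is silylated (TBSCl, imidazole) to (4-bromo-2,6-dimethoxyphenoxy)(tert-butyl)dimethylsilane F5 and converted with magnesium in THF into [4-(tert-butyldimethylsilyloxy)-3,5-dimethoxyphenyl]magnesium bromide F6. Three equivalents add at −78 °C to the open hydroxy-aldehyde form of 12 to give (1RS,2R)-1-[4-(tert-butyldimethylsilyloxy)-3,5-dimethoxyphenyl]-2-[2-hydroxy-6-methoxy-4-(prop-2-en-1-yl)phenoxy]propan-1-ol F7. Acid (TsOH, CH2Cl2) ionises the benzylic alcohol and the ortho phenol closes ring B under thermodynamic control to tert-butyl{4-[(2R,3R)-5-methoxy-3-methyl-7-(prop-2-en-1-yl)-2,3-dihydro-1,4-benzodioxin-2-yl]-2,6-dimethoxyphenoxy}dimethylsilane F8. TBAF in THF then gives 15.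

**Step 2.**
- Most likely to go wrong: incomplete transfer of the allyl group to the para carbon, or decomposition at about 195 °C (loss of the formyl group when the allyl group visits the formyl-bearing ortho carbon, autoxidation of the aldehyde).
- Fallback: it replaces the sigmatropic shift by a cross-coupling. It sets out from 1 and comes back at 5. Bromination of 1 para to the hydroxyl group (Br2, NaOAc, AcOH) gives 5-bromo-2-hydroxy-3-methoxybenzaldehyde F9, and Stille coupling with allyltributylstannane (Pd(PPh3)4, DMF, 90 °C) gives 5.

## Further compounds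

F1 | step 4 | ethyl (2R)-2-[2-formyl-6-methoxy-4-(prop-2-en-1-yl)phenoxy]propanoate | CCOC(=O)[C@@H](C)Oc1c(OC)cc(CC=C)cc1C=O
F2 | step 4 | ethyl (2R)-2-[2-(formyloxy)-6-methoxy-4-(prop-2-en-1-yl)phenoxy]propanoate | CCOC(=O)[C@@H](C)Oc1c(OC)cc(CC=C)cc1OC=O
F3 | step 4 | ethyl (2R)-2-[2-hydroxy-6-methoxy-4-(prop-2-en-1-yl)phenoxy]propanoate | CCOC(=O)[C@@H](C)Oc1c(OC)cc(CC=C)cc1O
F4 | step 4 | (3R)-5-methoxy-3-methyl-7-(prop-2-en-1-yl)-1,4-benzodioxin-2(3H)-one | C=CCc1cc(OC)c2c(c1)OC(=O)[C@@H](C)O2
F5 | step 5 | (4-bromo-2,6-dimethoxyphenoxy)(tert-butyl)dimethylsilane | COc1cc(Br)cc(OC)c1O[Si](C)(C)C(C)(C)C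
F6 | step 5 | [4-(tert-butyldimethylsilyloxy)-3,5-dimethoxyphenyl]magnesium bromide | COc1cc([Mg]Br)cc(OC)c1O[Si](C)(C)C(C)(C)C
F7 | step 5 | (1RS,2R)-1-[4-(tert-butyldimethylsilyloxy)-3,5-dimethoxyphenyl]-2-[2-hydroxy-6-methoxy-4-(prop-2-en-1-yl)phenoxy]propan-1-ol | C=CCc1cc(O)c(O[C@H](C)C(O)c2cc(OC)c(O[Si](C)(C)C(C)(C)C)c(OC)c2)c(OC)c1
F8 | step 5 | tert-butyl{4-[(2R,3R)-5-methoxy-3-methyl-7-(prop-2-en-1-yl)-2,3-dihydro-1,4-benzodioxin-2-yl]-2,6-dimethoxyphenoxy}dimethylsilane | C=CCc1cc(OC)c2c(c1)O[C@H](c1cc(OC)c(O[Si](C)(C)C(C)(C)C)c(OC)c1)[C@@H](C)O2
F9 | step 2 | 5-bromo-2-hydroxy-3-methoxybenzaldehyde | COc1cc(Br)cc(C=O)c1O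
A1 | alternative 1 | (1RS,2R)-1-(4-hydroxy-3,5-dimethoxyphenyl)-2-[2-hydroxy-6-methoxy-4-(prop-2-en-1-yl)phenoxy]propan-1-ol | C=CCc1cc(O)c(O[C@H](C)C(O)c2cc(OC)c(O)c(OC)c2)c(OC)c1
A2 | alternative 2 | 2,6-dimethoxy-4-[(1E)-prop-1-en-1-yl]phenol | C/C=C/c1cc(OC)c(O)c(OC)c1
A3 | alternative 2 | racemic trans-4-[5-methoxy-3-methyl-7-(prop-2-en-1-yl)-2,3-dihydro-1,4-benzodioxin-2-yl]-2,6-dimethoxyphenol (both enantiomers) | C=CCc1cc(OC)c2c(c1)O[C@H](c1cc(OC)c(O)c(OC)c1)[C@@H](C)O2.C=CCc1cc(OC)c2c(c1)O[C@@H](c1cc(OC)c(O)c(OC)c1)[C@H](C)O2
A4 | alternative 3 | triisopropyl{2,6-dimethoxy-4-[(1E)-prop-1-en-1-yl]phenoxy}silane | C/C=C/c1cc(OC)c(O[Si](C(C)C)(C(C)C)C(C)C)c(OC)c1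
A5 | alternative 3 | (1R,2R)-1-[3,5-dimethoxy-4-(triisopropylsilyloxy)phenyl]propane-1,2-diol | C[C@@H](O)[C@H](O)c1cc(OC)c(O[Si](C(C)C)(C(C)C)C(C)C)c(OC)c1
A6 | alternative 3 | 1,2-dibromo-3-methoxy-5-(prop-2-en-1-yl)benzene | C=CCc1cc(Br)c(Br)c(OC)c1
A7 | alternative 3 | triisopropyl{4-[(2R,3R)-5-methoxy-3-methyl-7-(prop-2-en-1-yl)-2,3-dihydro-1,4-benzodioxin-2-yl]-2,6-dimethoxyphenoxy}silane | C=CCc1cc(OC)c2c(c1)O[C@H](c1cc(OC)c(O[Si](C(C)C)(C(C)C)C(C)C)c(OC)c1)[C@@H](C)O2
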